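**Strategy.** The plan rests on cutting ring A (C4a, C5, C6, C7, C8, C8a) off a terpene-derived ring B: (R)-carvone supplies C1–C4, C4a and C8a with the trans C1/C4 pair already in place. A semicyclic 2-silyloxydiene (C6=C5(OTIPS)–C4a=C8a) built on that ring takes up a propiolate ester in a [4+2] cycloaddition and is dehydrogenated in the same flask. One operation therefore forms C6–C7 and C8–C8a and delivers the benzene ring with the C5 oxygen para to the C8 carboxyl. Phenol (TIPS) and acid (2-trimethylsilylethyl) are masked for one final fluoride release; C11 and the C12–C16 chain follow by catalyst-controlled hydroboration and sp3–sp2 coupling.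

Key step: step 6

Remark (numbering): ring B = C1–C4, C4a, C8a; ring A = C4a, C5–C8, C8a; the side chain is C11 (on C1), C12–C15 and C16 (CH2O). In this numbering the target is 1S,4R,11S,15R.

Remark (assumption): the facial sense of the copper hydride catalyst in step 7 is set by the ligand. Both enantiomers of DTBM-SEGPHOS are commercial; the route is written for whichever a first run shows to be the one that delivers the 11S product.

Remark (design): the carboxyl is carried as a 2-(trimethylsilyl)ethyl ester and the phenol as a TIPS ether, because a simple alkyl benzoate could not be hydrolysed once the base-sensitive C16 ester is in place.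

**Route**

Step 1
Reactants: 1 (R)-(−)-carvone
Product: 3 (2R,5R)-2-methyl-5-(prop-1-en-2-yl)cyclohexan-1-one (trans-dihydrocarvone), via lithium enolate 2 (not isolated)
Conditions: L-Selectride, THF, −78 °C; then AcOH, −78 °C → rt
Reagents that add atoms: none
Why: Conjugate reduction of a β-unsubstituted cyclohexenone with a bulky borohydride gives enolate 2, and its axial protonation, backed by the thermodynamic preference for the diequatorial isomer, should place the C2 methyl trans to the isopropenyl group; any cis epimer is removed by chromatography after brief base equilibration.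

Step 2
Reactants: 3 (2R,5R)-2-methyl-5-(prop-1-en-2-yl)cyclohexan-1-one
Product: 5 (3R,6R)-6-methyl-3-(prop-1-en-2-yl)cyclohex-1-en-1-yl trifluoromethanesulfonate, via kinetic lithium enolate 4 (not isolated)
Conditions: LDA (commercial solution), THF, −78 °C; then PhNTf2, −78 → 0 °C
Reagents that add atoms: N-phenylbis(trifluoromethanesulfonimide), O=S(=O)(N(c1ccccc1)S(=O)(=O)C(F)(F)F)C(F)(F)F
Why: Kinetic deprotonation by LDA takes a proton from the unhindered ring methylene and O-triflation fixes the double bond toward the carbon that becomes C8a, leaving the methyl-bearing centre untouched (kinetic enol triflate formation).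

Step 3
Reactants: 5 (3R,6R)-6-methyl-3-(prop-1-en-2-yl)cyclohex-1-en-1-yl trifluoromethanesulfonate; 6 tributyl(1-ethoxyethenyl)stannane
Product: 8 1-[(3R,6R)-6-methyl-3-(prop-1-en-2-yl)cyclohex-1-en-1-yl]ethan-1-one, via ethoxydiene 7 (not isolated)
Conditions: Pd(PPh3)4 (5 mol%), LiCl, THF, 65 °C; then 1 M HCl, rt
Reagents that add atoms: water, O
Why: Stille coupling of an alkenyl triflate with an acyl-anion equivalent gives dienyl ether 7, whose enol ether is hydrolysed by dilute acid to the methyl ketone without moving the ring double bond.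

Step 4
Reactants: 8 1-[(3R,6R)-6-methyl-3-(prop-1-en-2-yl)cyclohex-1-en-1-yl]ethan-1-one
Product: 10 triisopropyl({1-[(3R,6R)-6-methyl-3-(prop-1-en-2-yl)cyclohex-1-en-1-yl]ethenyl}oxy)silane, via cross-conjugated lithium dienolate 9 (not isolated)
Conditions: LDA (commercial solution), THF, −78 °C; then TIPSOTf, −78 → 0 °C
Reagents that add atoms: triisopropylsilyl trifluoromethanesulfonate, CC(C)[Si](OS(=O)(=O)C(F)(F)F)(C(C)C)C(C)C
Why: Kinetic enolisation of a methyl enone removes an acetyl-methyl proton and not the doubly allylic γ-hydrogen, so O-silylation gives the 2-silyloxy-1,3-diene with the ring stereocentre intact; the bulky TIPS group makes the dienol ether robust enough to purify on base-washed silica.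

Step 5
Reactants: 11 propiolic acid; 12 2-(trimethylsilyl)ethan-1-ol
Product: 13 2-(trimethylsilyl)ethyl prop-2-ynoate
Conditions: DCC, DMAP (5 mol%), CH2Cl2, −20 → 0 °C
Reagents that add atoms: none
Why: Steglich esterification at low temperature gives the fluoride-cleavable ynoate without conjugate addition to the triple bond.

Step 6
Reactants: 10 triisopropyl({1-[(3R,6R)-6-methyl-3-(prop-1-en-2-yl)cyclohex-1-en-1-yl]ethenyl}oxy)silane; 13 2-(trimethylsilyl)ethyl prop-2-ynoate
Product: 15 2-(trimethylsilyl)ethyl (5R,8S)-5-methyl-8-(prop-1-en-2-yl)-4-[(triisopropylsilyl)oxy]-5,6,7,8-tetrahydronaphthalene-1-carboxylate, via cyclohexa-1,4-diene cycloadduct 14 (not isolated)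
Conditions: toluene, 110 °C (sealed tube); then DDQ (1.1 equiv), 0 °C → rt
Reagents that add atoms: none
Why: The electron-rich diene C6=C5(OTIPS)–C4a=C8a of 10 and ynoate 13 combine in a thermal, concerted but asynchronous [4+2] cycloaddition to give 1,4-cyclohexadiene 14; DDQ then abstracts hydride from the doubly allylic C8a–H (the cation is stabilised by the C5 silyloxy group) and a proton is lost from C6, which gives the benzene ring. The closest known reaction type is the Diels–Alder reaction of 2-silyloxy-1,3-dienes with propiolate esters followed by quinone dehydrogenation to 4-silyloxybenzoates. Ring A (C4a, C5, C6, C7, C8, C8a) is closed by intermolecular [4+2] annulation onto the existing ring B, with C6–C7 and C8–C8a formed in the same step. No lasting stereocentre is created (C8a of 14 is erased on aromatisation), and C1 and C4 are sp3 spectators that nothing in the flask should epimerise. The selectivity needed is regiochemical: the enol ether terminus C6 carries the largest HOMO coefficient and bonds to the β-carbon of the ynoate, an orientation that the alkyl substituent on C8a reinforces, so the ester lands on C8, para to the C5 oxygen. One equivalent of DDQ at room temperature and the robust TIPS group should leave the benzylic C1–H and C4–H bonds and the O–Si bond intact.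

Step 7
Reactants: 15 2-(trimethylsilyl)ethyl (5R,8S)-5-methyl-8-(prop-1-en-2-yl)-4-[(triisopropylsilyl)oxy]-5,6,7,8-tetrahydronaphthalene-1-carboxylate
Product: 16 2-(trimethylsilyl)ethyl (5R,8S)-5-methyl-8-[(2S)-1-(4,4,5,5-tetramethyl-1,3,2-dioxaborolan-2-yl)propan-2-yl]-4-[(triisopropylsilyl)oxy]-5,6,7,8-tetrahydronaphthalene-1-carboxylate
Conditions: CuCl (5 mol%), DTBM-SEGPHOS (6 mol%) of the handedness that delivers 11S, NaOtBu (10 mol%), HBpin, toluene, rt
Reagents that add atoms: pinacolborane, [H]B1OC(C)(C)C(C)(C)O1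
Why: Copper hydride-catalysed anti-Markovnikov hydroboration of an unactivated 1,1-disubstituted alkene: the ligand-controlled hydrocupration delivers hydrogen to one face of C11 and the primary alkylcopper is borylated with retention, so C11 is set by the catalyst and not by the uncertain bias of the neighbouring C1 centre.

Step 8
Reactants: 17 methyl (S)-3-hydroxy-2-methylpropanoate (Roche ester)
Product: 18 methyl (S)-3-[(tert-butyldimethylsilyl)oxy]-2-methylpropanoate
Conditions: TBSCl, imidazole, CH2Cl2, rt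
Reagents that add atoms: tert-butyldimethylsilyl chloride, CC(C)(C)[Si](C)(C)Cl
Why: Standard silylation of a primary alcohol; the stereocentre (future C15) is not involved.

Step 9
Reactants: 18 methyl (S)-3-[(tert-butyldimethylsilyl)oxy]-2-methylpropanoate
Product: 19 (S)-3-[(tert-butyldimethylsilyl)oxy]-2-methylpropanal
Conditions: DIBAL-H (1.05 equiv), CH2Cl2, −78 °C; MeOH, aq. Rochelle salt
Reagents that add atoms: none
Why: Partial reduction of an ester with DIBAL-H at −78 °C stops at the aldehyde oxidation level until work-up; the aldehyde is used crude and cold so that its α-centre should not epimerise.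

Step 10
Reactants: 19 (S)-3-[(tert-butyldimethylsilyl)oxy]-2-methylpropanal
Product: 20 tert-butyl{[(2R,3E)-4-iodo-2-methylbut-3-en-1-yl]oxy}dimethylsilane
Conditions: CrCl2, CHI3, THF, 0 °C → rt
Reagents that add atoms: iodoform, IC(I)I
Why: Takai olefination converts the aldehyde into the (E)-alkenyl iodide (C13=C14) under non-basic conditions that should leave the α-stereocentre intact; the descriptor changes from S to R only because the priorities change.

Step 11
Reactants: 16 2-(trimethylsilyl)ethyl (5R,8S)-5-methyl-8-[(2S)-1-(4,4,5,5-tetramethyl-1,3,2-dioxaborolan-2-yl)propan-2-yl]-4-[(triisopropylsilyl)oxy]-5,6,7,8-tetrahydronaphthalene-1-carboxylate; 20 tert-butyl{[(2R,3E)-4-iodo-2-methylbut-3-en-1-yl]oxy}dimethylsilane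
Product: 21 2-(trimethylsilyl)ethyl (5R,8S)-8-[(2S,4E,6R)-7-[(tert-butyldimethylsilyl)oxy]-6-methylhept-4-en-2-yl]-5-methyl-4-[(triisopropylsilyl)oxy]-5,6,7,8-tetrahydronaphthalene-1-carboxylate
Conditions: Pd(OAc)2 (5 mol%), RuPhos (10 mol%), K3PO4, toluene/H2O (10:1), 80 °C
Reagents that add atoms: none
Why: Suzuki–Miyaura coupling of a primary alkyl pinacol boronate with an alkenyl iodide under a bulky dialkylbiarylphosphine–palladium catalyst forms C12–C13; neither C11 nor C15 takes part, and the hindered aryl ester and TIPS ether should tolerate aqueous phosphate.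

Step 12
Reactants: 21 2-(trimethylsilyl)ethyl (5R,8S)-8-[(2S,4E,6R)-7-[(tert-butyldimethylsilyl)oxy]-6-methylhept-4-en-2-yl]-5-methyl-4-[(triisopropylsilyl)oxy]-5,6,7,8-tetrahydronaphthalene-1-carboxylate
Product: 22 2-(trimethylsilyl)ethyl (5R,8S)-8-[(2S,6R)-7-[(tert-butyldimethylsilyl)oxy]-6-methylheptan-2-yl]-5-methyl-4-[(triisopropylsilyl)oxy]-5,6,7,8-tetrahydronaphthalene-1-carboxylate
Conditions: H2 (1 atm), PtO2 (5 mol%), EtOAc, rt
Reagents that add atoms: none
Why: Platinum-catalysed hydrogenation saturates the 1,2-disubstituted C13=C14 alkene with little double-bond migration, so the allylic C15 centre should keep its configuration, and the arene, esters and silyl ethers are inert at 1 atm.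

Step 13
Reactants: 22 2-(trimethylsilyl)ethyl (5R,8S)-8-[(2S,6R)-7-[(tert-butyldimethylsilyl)oxy]-6-methylheptan-2-yl]-5-methyl-4-[(triisopropylsilyl)oxy]-5,6,7,8-tetrahydronaphthalene-1-carboxylate
Product: 23 2-(trimethylsilyl)ethyl (5R,8S)-8-[(2S,6R)-7-hydroxy-6-methylheptan-2-yl]-5-methyl-4-[(triisopropylsilyl)oxy]-5,6,7,8-tetrahydronaphthalene-1-carboxylate
Conditions: CSA (10 mol%), MeOH/CH2Cl2 (1:1), 0 °C
Reagents that add atoms: none
Why: Acid-catalysed methanolysis removes a primary alkyl TBS ether far faster than the hindered aryl TIPS ether, and the silylethyl ester is stable to mild acid (selective desilylation).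

Step 14
Reactants: 23 2-(trimethylsilyl)ethyl (5R,8S)-8-[(2S,6R)-7-hydroxy-6-methylheptan-2-yl]-5-methyl-4-[(triisopropylsilyl)oxy]-5,6,7,8-tetrahydronaphthalene-1-carboxylate; 24 4-methylpent-3-enoic acid
Product: 25 2-(trimethylsilyl)ethyl (5R,8S)-5-methyl-8-[(2S,6R)-6-methyl-7-[(4-methylpent-3-enoyl)oxy]heptan-2-yl]-4-[(triisopropylsilyl)oxy]-5,6,7,8-tetrahydronaphthalene-1-carboxylate
Conditions: PPh3, DIAD, THF, 0 °C → rt
Reagents that add atoms: none
Why: Mitsunobu esterification activates the primary C16 alcohol and not the acid, so the β,γ-unsaturated acid is never converted into an enolisable acyl donor and its double bond should stay out of conjugation; C16 is a CH2 group, so no stereocentre is touched.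

Step 15
Reactants: 25 2-(trimethylsilyl)ethyl (5R,8S)-5-methyl-8-[(2S,6R)-6-methyl-7-[(4-methylpent-3-enoyl)oxy]heptan-2-yl]-4-[(triisopropylsilyl)oxy]-5,6,7,8-tetrahydronaphthalene-1-carboxylate
Product: 26 (5R,8S)-4-hydroxy-5-methyl-8-[(2S,6R)-6-methyl-7-[(4-methylpent-3-enoyl)oxy]heptan-2-yl]-5,6,7,8-tetrahydronaphthalene-1-carboxylic acid
Conditions: TBAF, THF, 0 °C → rt; then 0.5 M HCl
Reagents that add atoms: none
Why: Fluoride attacks silicon in both masking groups, cleaving the aryl silyl ether directly and fragmenting the silylethyl ester to carboxylate, ethene and fluorotrimethylsilane, while the aliphatic C16 ester should survive a short, cold exposure (fluoride-induced global deprotection).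

**Compound list**

1 | (R)-(−)-carvone, (5R)-2-methyl-5-(prop-1-en-2-yl)cyclohex-2-en-1-one | CC(=C)[C@@H]1CC=C(C)C(=O)C1 | starting material
2 | lithium (5R)-2-methyl-5-(prop-1-en-2-yl)cyclohex-1-en-1-olate | [Li+].CC(=C)[C@@H]1CCC(C)=C([O-])C1 | intermediate (not isolated)
3 | (2R,5R)-2-methyl-5-(prop-1-en-2-yl)cyclohexan-1-one | CC(=C)[C@@H]1CC[C@@H](C)C(=O)C1 | intermediate
4 | lithium (3R,6R)-6-methyl-3-(prop-1-en-2-yl)cyclohex-1-en-1-olate | [Li+].CC(=C)[C@@H]1CC[C@@H](C)C([O-])=C1 | intermediate (not isolated)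
5 | (3R,6R)-6-methyl-3-(prop-1-en-2-yl)cyclohex-1-en-1-yl trifluoromethanesulfonate | CC(=C)[C@@H]1CC[C@@H](C)C(OS(=O)(=O)C(F)(F)F)=C1 | intermediate
6 | tributyl(1-ethoxyethenyl)stannane | CCCC[Sn](CCCC)(CCCC)C(=C)OCC | starting material
7 | (3R,6R)-1-(1-ethoxyethenyl)-6-methyl-3-(prop-1-en-2-yl)cyclohex-1-ene | CC(=C)[C@@H]1CC[C@@H](C)C(C(=C)OCC)=C1 | intermediate (not isolated)
8 | 1-[(3R,6R)-6-methyl-3-(prop-1-en-2-yl)cyclohex-1-en-1-yl]ethan-1-one | CC(=C)[C@@H]1CC[C@@H](C)C(C(C)=O)=C1 | intermediate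
9 | lithium 1-[(3R,6R)-6-methyl-3-(prop-1-en-2-yl)cyclohex-1-en-1-yl]ethen-1-olate | [Li+].CC(=C)[C@@H]1CC[C@@H](C)C(C(=C)[O-])=C1 | intermediate (not isolated)
10 | triisopropyl({1-[(3R,6R)-6-methyl-3-(prop-1-en-2-yl)cyclohex-1-en-1-yl]ethenyl}oxy)silane | CC(=C)[C@@H]1CC[C@@H](C)C(C(=C)O[Si](C(C)C)(C(C)C)C(C)C)=C1 | intermediate
11 | propiolic acid (prop-2-ynoic acid) | C#CC(=O)O | starting material
12 | 2-(trimethylsilyl)ethan-1-ol | C[Si](C)(C)CCO | starting material
13 | 2-(trimethylsilyl)ethyl prop-2-ynoate | C#CC(=O)OCC[Si](C)(C)C | intermediate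
14 | 2-(trimethylsilyl)ethyl (5R,8R)-5-methyl-8-(prop-1-en-2-yl)-4-[(triisopropylsilyl)oxy]-3,5,6,7,8,8a-hexahydronaphthalene-1-carboxylate (both C8a epimers) | CC(=C)[C@@H]1CC[C@@H](C)C2=C(O[Si](C(C)C)(C(C)C)C(C)C)CC=C(C(=O)OCC[Si](C)(C)C)C12 | intermediate (not isolated)
15 | 2-(trimethylsilyl)ethyl (5R,8S)-5-methyl-8-(prop-1-en-2-yl)-4-[(triisopropylsilyl)oxy]-5,6,7,8-tetrahydronaphthalene-1-carboxylate | CC(=C)[C@@H]1CC[C@@H](C)c2c(O[Si](C(C)C)(C(C)C)C(C)C)ccc(C(=O)OCC[Si](C)(C)C)c21 | intermediate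
16 | 2-(trimethylsilyl)ethyl (5R,8S)-5-methyl-8-[(2S)-1-(4,4,5,5-tetramethyl-1,3,2-dioxaborolan-2-yl)propan-2-yl]-4-[(triisopropylsilyl)oxy]-5,6,7,8-tetrahydronaphthalene-1-carboxylate | CC1(C)OB(C[C@H](C)[C@@H]2CC[C@@H](C)c3c(O[Si](C(C)C)(C(C)C)C(C)C)ccc(C(=O)OCC[Si](C)(C)C)c32)OC1(C)C | intermediate
17 | methyl (S)-3-hydroxy-2-methylpropanoate (Roche ester) | OC[C@H](C)C(=O)OC | starting material
18 | methyl (S)-3-[(tert-butyldimethylsilyl)oxy]-2-methylpropanoate | CC(C)(C)[Si](C)(C)OC[C@H](C)C(=O)OC | intermediate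
19 | (S)-3-[(tert-butyldimethylsilyl)oxy]-2-methylpropanal | CC(C)(C)[Si](C)(C)OC[C@H](C)C=O | intermediate
20 | tert-butyl{[(2R,3E)-4-iodo-2-methylbut-3-en-1-yl]oxy}dimethylsilane | CC(C)(C)[Si](C)(C)OC[C@H](C)/C=C/I | intermediate
21 | 2-(trimethylsilyl)ethyl (5R,8S)-8-[(2S,4E,6R)-7-[(tert-butyldimethylsilyl)oxy]-6-methylhept-4-en-2-yl]-5-methyl-4-[(triisopropylsilyl)oxy]-5,6,7,8-tetrahydronaphthalene-1-carboxylate | CC(C)(C)[Si](C)(C)OC[C@H](C)/C=C/C[C@H](C)[C@@H]1CC[C@@H](C)c2c(O[Si](C(C)C)(C(C)C)C(C)C)ccc(C(=O)OCC[Si](C)(C)C)c21 | intermediate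
22 | 2-(trimethylsilyl)ethyl (5R,8S)-8-[(2S,6R)-7-[(tert-butyldimethylsilyl)oxy]-6-methylheptan-2-yl]-5-methyl-4-[(triisopropylsilyl)oxy]-5,6,7,8-tetrahydronaphthalene-1-carboxylate | CC(C)(C)[Si](C)(C)OC[C@H](C)CCC[C@H](C)[C@@H]1CC[C@@H](C)c2c(O[Si](C(C)C)(C(C)C)C(C)C)ccc(C(=O)OCC[Si](C)(C)C)c21 | intermediate
23 | 2-(trimethylsilyl)ethyl (5R,8S)-8-[(2S,6R)-7-hydroxy-6-methylheptan-2-yl]-5-methyl-4-[(triisopropylsilyl)oxy]-5,6,7,8-tetrahydronaphthalene-1-carboxylate | OC[C@H](C)CCC[C@H](C)[C@@H]1CC[C@@H](C)c2c(O[Si](C(C)C)(C(C)C)C(C)C)ccc(C(=O)OCC[Si](C)(C)C)c21 | intermediate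
24 | 4-methylpent-3-enoic acid | CC(C)=CCC(=O)O | starting material
25 | 2-(trimethylsilyl)ethyl (5R,8S)-5-methyl-8-[(2S,6R)-6-methyl-7-[(4-methylpent-3-enoyl)oxy]heptan-2-yl]-4-[(triisopropylsilyl)oxy]-5,6,7,8-tetrahydronaphthalene-1-carboxylate | CC(C)=CCC(=O)OC[C@H](C)CCC[C@H](C)[C@@H]1CC[C@@H](C)c2c(O[Si](C(C)C)(C(C)C)C(C)C)ccc(C(=O)OCC[Si](C)(C)C)c21 | intermediate
26 | (5R,8S)-4-hydroxy-5-methyl-8-[(2S,6R)-6-methyl-7-[(4-methylpent-3-enoyl)oxy]heptan-2-yl]-5,6,7,8-tetrahydronaphthalene-1-carboxylic acid | CC(C)=CCC(=O)OC[C@H](C)CCC[C@H](C)[C@@H]1CC[C@@H](C)c2c(O)ccc(C(=O)O)c21 | target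

**Step count.** Total: 15 steps. Longest linear sequence: 11 steps (steps 1–4, 6, 7 and 11–15, from (R)-carvone).

**Steps most likely to fail**

1. Step 7. The chiral copper hydride may turn over slowly on the hindered alkene, or may give poor facial selectivity at C11 if ligand and C1 centre are mismatched. The fallback sets out from 15 and replaces catalyst control by a stoichiometric dialkylborane. Hydroboration with 9-BBN in THF (rt → 50 °C) should give the B-alkyl-9-BBN adduct F1, which is not isolated. It is coupled in the same flask with iodide 20 (PdCl2(dppf), AsPh3, Cs2CO3, DMF/H2O, rt; B-alkyl Suzuki–Miyaura). The route is rejoined at 21, bypassing 16 and step 11. Any C11 epimer would be separated at the stage of the primary alcohol 23.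

2. Step 11. Transmetalation of the β-branched primary pinacol boronate may be slow, so that protodeboronation or β-hydride elimination competes and long heating in aqueous base starts to strip silyl groups. The fallback sets out from 16 and changes the coupling to an organozinc. Oxidation of the C–B bond (NaBO3·4H2O, THF/H2O) gives the primary alcohol F2. An Appel reaction (I2, PPh3, imidazole) gives the primary iodide F3. Zinc insertion (Zn dust, LiCl, THF) gives the alkylzinc iodide F4. Negishi coupling of F4 with 20 (Pd(PPh3)4, THF, rt → 50 °C) returns to the route at 21.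

3. Step 6. Cycloaddition at the hindered C8a terminus may be sluggish, so that thermal loss of the dienol ether competes before the oxidant is added. The fallback sets out from 10 and uses a more reactive acetylenic dienophile at the aldehyde oxidation level. Prop-2-ynal (toluene, rt → 60 °C) should give the cyclohexadiene carbaldehyde F5, which is dehydrogenated in the same flask with DDQ to the aryl aldehyde F6. Pinnick oxidation (NaClO2, NaH2PO4, 2-methyl-2-butene, t-BuOH/H2O) gives the benzoic acid F7. Mitsunobu esterification of F7 with 12 (PPh3, DIAD, THF) returns to the route at 15.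

**Further compounds**

F1 | step 7 | 2-(trimethylsilyl)ethyl (5R,8S)-8-[(2S)-1-(9-borabicyclo[3.3.1]nonan-9-yl)propan-2-yl]-5-methyl-4-[(triisopropylsilyl)oxy]-5,6,7,8-tetrahydronaphthalene-1-carboxylate | C[C@@H](CB3C4CCCC3CCC4)[C@@H]1CC[C@@H](C)c2c(O[Si](C(C)C)(C(C)C)C(C)C)ccc(C(=O)OCC[Si](C)(C)C)c21
F2 | step 11 | 2-(trimethylsilyl)ethyl (5R,8S)-8-[(2R)-1-hydroxypropan-2-yl]-5-methyl-4-[(triisopropylsilyl)oxy]-5,6,7,8-tetrahydronaphthalene-1-carboxylate | OC[C@H](C)[C@@H]1CC[C@@H](C)c2c(O[Si](C(C)C)(C(C)C)C(C)C)ccc(C(=O)OCC[Si](C)(C)C)c21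
F3 | step 11 | 2-(trimethylsilyl)ethyl (5R,8S)-8-[(2R)-1-iodopropan-2-yl]-5-methyl-4-[(triisopropylsilyl)oxy]-5,6,7,8-tetrahydronaphthalene-1-carboxylate | IC[C@H](C)[C@@H]1CC[C@@H](C)c2c(O[Si](C(C)C)(C(C)C)C(C)C)ccc(C(=O)OCC[Si](C)(C)C)c21
F4 | step 11 | {(2R)-2-[(1S,4R)-4-methyl-5-[(triisopropylsilyl)oxy]-8-{[2-(trimethylsilyl)ethoxy]carbonyl}-1,2,3,4-tetrahydronaphthalen-1-yl]propyl}zinc iodide | I[Zn]C[C@H](C)[C@@H]1CC[C@@H](C)c2c(O[Si](C(C)C)(C(C)C)C(C)C)ccc(C(=O)OCC[Si](C)(C)C)c21
F5 | step 6 | (5R,8R)-5-methyl-8-(prop-1-en-2-yl)-4-[(triisopropylsilyl)oxy]-3,5,6,7,8,8a-hexahydronaphthalene-1-carbaldehyde (both C8a epimers) | CC(=C)[C@@H]1CC[C@@H](C)C2=C(O[Si](C(C)C)(C(C)C)C(C)C)CC=C(C=O)C12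
F6 | step 6 | (5R,8S)-5-methyl-8-(prop-1-en-2-yl)-4-[(triisopropylsilyl)oxy]-5,6,7,8-tetrahydronaphthalene-1-carbaldehyde | CC(=C)[C@@H]1CC[C@@H](C)c2c(O[Si](C(C)C)(C(C)C)C(C)C)ccc(C=O)c21
F7 | step 6 | (5R,8S)-5-methyl-8-(prop-1-en-2-yl)-4-[(triisopropylsilyl)oxy]-5,6,7,8-tetrahydronaphthalene-1-carboxylic acid | CC(=C)[C@@H]1CC[C@@H](C)c2c(O[Si](C(C)C)(C(C)C)C(C)C)ccc(C(=O)O)c21
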